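The readings come from a simulation with made-up constants; noise was put on by code.

**Minutes of the meeting on the summer and spring flasks**

A small charge of J, 0.05 mol% on E, must first be turned into X by Z; the meeting then heard that X makes G from E, that X and G park as D, and that Z takes D on to L.

| flask | E | Z | J | remark | time |
|---|---|---|---|---|---|
| Sunday's | 0.40 M | 0.95 equiv | 0.05 mol% | run made earlier |  |
| Monday's | 0.60 M | 0.95 equiv | 0.05 mol% | run made earlier |  |
| Thursday's | 0.80 M | 0.95 equiv | 0.1 mol% | run made earlier |  |
| summer | 0.80 M | 0.950 equiv | 0.05 mol% |  | 6.0 min |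
| spring | 0.80 M | 0.950 equiv | 0.05 mol% |  | 12 min |

| run | time / min | E / % | L / % | G / % |
|---|---|---|---|---|
| Sunday's | 0.833 | 96.4 | 2.0 | 3.3 |
| Sunday's | 1.50 | 90.4 | 1.0 | 8.5 |
| Sunday's | 2.50 | 76.9 | 1.7 | 22.8 |
| Sunday's | 3.00 | 70.5 | 0.4 | 28.4 |
| Sunday's | 4.00 | 57.3 | 0.8 | 42.8 |
| Sunday's | 5.00 | 43.9 | 3.2 | 55.0 |
| Sunday's | 6.00 | 33.1 | 4.7 | 61.9 |
| Monday's | 0.833 | 92.4 | 0.8 | 6.7 |
| Monday's | 1.50 | 80.5 | 0 | 19.1 |
| Monday's | 2.50 | 60.7 | 1.3 | 38.1 |
| Monday's | 3.00 | 53.2 | 5.2 | 46.2 |
| Monday's | 4.00 | 35.0 | 7.2 | 58.8 |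
| Monday's | 5.00 | 22.5 | 10.1 | 66.8 |
| Monday's | 6.00 | 15.3 | 16.1 | 69.2 |
| Thursday's | 0.500 | 92.0 | 3.7 | 11.0 |
| Thursday's | 1.50 | 53.7 | 5.2 | 43.3 |
| Thursday's | 3.00 | 17.4 | 17.3 | 67.0 |
| Thursday's | 4.00 | 6.7 | 31.0 | 64.9 |
| Thursday's | 6.00 | 1.1 | 47.7 | 51.1 |

(each reading ± 1 percentage point)

1. which of these there is most of at the end, counted by the E in it, summer (G / L / E)
2. which of these there is most of at the end, counted by the E in it, spring (G / L / E)
3. amount of the one of these that there is most of at the end, in percent of the E charged, summer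
4. amount of the one of these that there is most of at the end, in percent of the E charged, spring

- what may be going on: E + X -> X + G; X + G <-> D; Z + D -> X + L; Z + J -> X + Q

I, taking the minutes, argued that two rates should be divided. E is lost in step with cE·cX, and L forms in step with cZ·cD, while cD follows cG·cX as long as parking keeps pace, so X and time drop out. L made per E lost is then R = κ·cZ·cG/cE, where κ is the split constant, a selectivity factor. Each unit of ln(cE) lost therefore adds κ·cZ·cG of L.

Thursday's readings from 1.50 min to 3.00 min gave 12 percentage points of L for 36 points of E, and with the mean amounts a reading of κ = 0.321 /M.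

At Thursday's last reading, E 1.1% with a scatter of 1 point, L stood at 47.7% and G at 51.1%. One unit of ln(cE) was then worth 6.2 points, so I reckoned that a further fall of E by a factor of 1.32 would bring L level with G. Spring has half of Thursday's J for twice the time, and by the product of the two it reaches Thursday's last reading, where G stood 3.4 points ahead of L, short of that point. But Sunday's run, on one fixed charge of J, read a first-order loss of E of 0.0963 /min from 0.833 min to 1.50 min and a faster one of 0.282 /min from 5.00 min to 6.00 min, which I read as X still forming from J as the minutes pass, so I expected spring's longer time to carry it past that point, with L ahead. Summer I placed near Thursday's readings at 3.00 min and 4.00 min, with G ahead.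

The forecast's author named G at 65% for summer and L at 53% for spring, adding: “This is a close call”.

The summer flask gave G at 65.1%, and the spring flask L at 58.1%, 5.1 points above the forecast.

    E + X → X + G (k = 50.0 /M/s)
    X + G ⇌ D (K = 1.10 /M, k = 120 /M/s)
    Z + D → X + L (k = 15.0 /M/s)
    Z + J → X + Q (k = 0.00710 /M/s)

In spring, E fell from 6.37% at 6.00 min to 0.0725% at 12.0 min, which is 4.47 units of ln(cE). With mean amounts, κ turns this into 32 points of L on the 28.5% already there, or 60.5% against the flask's 58.1%. The neighbour with 0.380 equiv of Z holds, at 12.0 min, E 1.40% and 47.8% of its Z, so there R = 2.62. That neighbour stands at L 19.8% and G 78.8%.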